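## Retrosynthetic overview

1. The side chain is finished last: C10=C11 by cross-metathesis, the C8 acetate by acylation, and the C8 stereocentre by Brown allylation of an α-methylene aldehyde made by allylic oxidation of an isopropenyl group.
2. The C2 angelate comes from acylation of an epoxy alcohol, the oxirane from hydroxyl-directed epoxidation of C3=C4, and the C2 hydroxyl from Luche reduction of the carvone enone.
3. The key disconnection is the C1–O bond, made first by a cis-selective α′-angeloyloxylation of (R)-carvone through a silver angelate/iodine relay on its silyl dienol ether; this centre then steers C2, C3 and C4.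
4. Ring order: the cyclohexane ring and C6 come from (R)-carvone; the only ring formed is the oxirane (step 3).

Locants: bisabolane numbering of the target. Ring C1 and C2 carry the ester oxygens, C3 the methyl, C3/C4 the epoxide, C5 is CH2, C6 carries the side chain C7(=C14H2)–C8–C9–C10=C11. In carvone, C2 is the carbonyl carbon and C1 the α′-CH2. β is the ring face of the C6 substituent, α the other face.

Assumption: (R)-carvone, angelic acid and (−)-B-allyldiisopinocampheylborane (pentane solution) are bought; silver angelate is made in the flask.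

## Route

Step 1
Reactants: 1 (R)-(−)-carvone; 2 angelic acid
Product: 5 1β-angeloyloxy enone [(1R,6S)-3-methyl-2-oxo-6-(prop-1-en-2-yl)cyclohex-3-en-1-yl (2Z)-2-methylbut-2-enoate], via silyl dienol ether 3 (not isolated), via 1α-iodo ketone 4 (not isolated)
Conditions: LiN(i-Pr)2 (1.1 equiv), THF, −78 °C, then Me3SiCl; volatiles removed, pentane filtration; crude 3 added to AgO2CC(Me)=CHMe (2.2 equiv, from 2 and Ag2O, 4 Å sieves) and I2 (1.05 equiv), CH2Cl2, dark, −78 → −20 °C; aq. NaHCO3/Na2S2O3
Reagents that add atoms: angelic acid (as its silver salt), C/C=C(/C)C(=O)O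
Why: Proposed new method: the kinetic silyl dienol ether 3 is iodinated at C1 anti to the 6β-isopropenyl group by the acyl hypoiodite formed from AgO2CC(Me)=CHMe and I2, and because iodide is removed as AgI the 1α-iodo ketone 4 cannot epimerise before angelate displaces it with inversion under Ag+ assistance (direct SN2 or through a Prévost-type bridged acyloxonium ion), so the new C1–O bond is set syn to the isopropenyl group, the contra-steric result of a Woodward–Prévost sequence; the closest known reaction types are the Prévost/Woodward iodo-acyloxylation of alkenes and the silver carboxylate–iodine α-acyloxylation of simple enol silyl ethers, not yet shown on a cross-conjugated dienol ether, with an unsaturated carboxylate or as a stereoinvertive relay.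

Step 2
Reactants: 5 1β-angeloyloxy enone
Product: 6 allylic alcohol [(1R,2S,6S)-2-hydroxy-3-methyl-6-(prop-1-en-2-yl)cyclohex-3-en-1-yl (2Z)-2-methylbut-2-enoate; OH, ester and isopropenyl all cis]
Conditions: NaBH4, CeCl3·7H2O, MeOH, −78 °C
Reagents that add atoms: none
Why: Luche 1,2-reduction in which axial hydride delivery anti to the axial 1β-acyloxy group (polar Felkin–Anh, as in carvone → cis-carveol) puts the new C2 hydroxyl on the β face; any 1,2-angeloyl shift is harmless because both oxygens end as angelates.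

Step 3
Reactants: 6 allylic alcohol
Product: 7 epoxy alcohol [1β-angeloyloxy-3β,4β-epoxy-6β-isopropenyl-3α-methylcyclohexan-2β-ol; 1R,2R,3R,4S,6S]
Conditions: VO(acac)2 (5 mol %), t-BuOOH (1.5 equiv, decane), CH2Cl2, 0 °C → rt
Reagents that add atoms: tert-butyl hydroperoxide, CC(C)(C)OO
Why: Hydroxyl-directed vanadium epoxidation (Sharpless–Michaelson) delivers oxygen to C3=C4 syn to the 2β-OH, setting C3 and C4 as the β-epoxide and leaving the isopropenyl and angelate alkenes untouched.

Step 4
Reactants: 7 epoxy alcohol; 2 angelic acid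
Product: 8 bis-angelate [1β,2β-bis(angeloyloxy)-3β,4β-epoxy-6β-isopropenyl-3α-methylcyclohexane; 1R,2R,3S,4S,6S]
Conditions: 2 (3 equiv), 2,4,6-trichlorobenzoyl chloride (3 equiv), Et3N, toluene, rt; then 7, 75 °C, no DMAP
Reagents that add atoms: angelic acid, C/C=C(/C)C(=O)O
Why: Yamaguchi mixed-anhydride esterification acylates the hindered C2 alcohol without a nucleophilic catalyst, which avoids angelate-to-tiglate isomerisation and changes no stereocentre.

Step 5
Reactants: 8 bis-angelate
Product: 10 enal [6β-(3-oxoprop-1-en-2-yl) analogue of 8], via allylic alcohol 9 (not isolated)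
Conditions: SeO2 (0.5 equiv), t-BuOOH (3 equiv), CH2Cl2, rt; filter; MnO2, CH2Cl2, rt
Reagents that add atoms: tert-butyl hydroperoxide, CC(C)(C)OO; selenium dioxide (oxygen carrier), O=[Se]=O
Why: Riley allylic oxidation (ene reaction then [2,3]-shift) takes the isopropenyl methyl, the ring C6–H being hindered and deactivated by the neighbouring C1 ester, and MnO2 then oxidises the primary allylic alcohol to the α-methylene aldehyde.

Step 6
Reactants: 10 enal; 11 (−)-B-allyldiisopinocampheylborane
Product: 13 homoallylic alcohol [6β-[(3S)-3-hydroxyhexa-1,5-dien-2-yl] analogue of 8; 8S], via borinate ester 12 (not isolated)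
Conditions: 11 (1.2 equiv), Et2O, −78 °C; then HOCH2CH2NH2, rt
Reagents that add atoms: (−)-B-allyldiisopinocampheylborane, C=CCB([C@@H]1C[C@@H]2C[C@H]([C@H]1C)C2(C)C)[C@@H]1C[C@@H]2C[C@H]([C@H]1C)C2(C)C
Why: Brown asymmetric allylboration through a chair Zimmerman–Traxler transition state, in which the (+)-α-pinene-derived reagent adds allyl to the Si face of the aldehyde and sets C8 as S under reagent control, while esters and epoxide are inert at −78 °C and the non-oxidative work-up spares the angelates.

Step 7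
Reactants: 13 homoallylic alcohol; 14 acetic anhydride
Product: 15 acetate [6β-[(3S)-3-acetoxyhexa-1,5-dien-2-yl] analogue of 8]
Conditions: Ac2O, pyridine, DMAP (5 mol %), CH2Cl2, 0 °C
Reagents that add atoms: acetic anhydride, CC(=O)OC(C)=O
Why: Standard acylation of the secondary allylic alcohol, with retention at C8.

Step 8
Reactants: 15 acetate; 16 2-methyl-2-butene
Product: 17 target [(1R,2R,3S,4S,6S,8S)-8-acetoxy-1,2-bis(angeloyloxy)-3,4-epoxybisabola-7(14),10-diene]
Conditions: second-generation Grubbs catalyst (5 mol %), 2-methyl-2-butene (excess)/CH2Cl2, 40 °C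
Reagents that add atoms: 2-methyl-2-butene, CC=C(C)C
Why: Olefin cross-metathesis engages only the monosubstituted alkene (the 1,1-disubstituted and conjugated trisubstituted alkenes do not react) and the new C10=C11 bond carries no stereochemistry.

## Compound list

1 | (R)-(−)-carvone, (5R)-2-methyl-5-(prop-1-en-2-yl)cyclohex-2-en-1-one | C=C(C)[C@@H]1CC=C(C)C(=O)C1 | starting material
2 | angelic acid, (2Z)-2-methylbut-2-enoic acid | C/C=C(/C)C(=O)O | starting material
3 | silyl dienol ether, trimethyl{[(6R)-3-methyl-6-(prop-1-en-2-yl)cyclohexa-1,3-dien-2-yl]oxy}silane | C=C(C)[C@@H]1CC=C(C)C(O[Si](C)(C)C)=C1 | intermediate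
4 | 1α-iodo ketone, (5S,6S)-6-iodo-2-methyl-5-(prop-1-en-2-yl)cyclohex-2-en-1-one (iodine trans to isopropenyl) | C=C(C)[C@@H]1CC=C(C)C(=O)[C@H]1I | intermediate
5 | 1β-angeloyloxy enone, (1R,6S)-3-methyl-2-oxo-6-(prop-1-en-2-yl)cyclohex-3-en-1-yl (2Z)-2-methylbut-2-enoate (ester cis to isopropenyl) | C=C(C)[C@@H]1CC=C(C)C(=O)[C@@H]1OC(=O)/C(C)=C\C | intermediate
6 | allylic alcohol, (1R,2S,6S)-2-hydroxy-3-methyl-6-(prop-1-en-2-yl)cyclohex-3-en-1-yl (2Z)-2-methylbut-2-enoate (all cis) | C=C(C)[C@@H]1CC=C(C)[C@H](O)[C@@H]1OC(=O)/C(C)=C\C | intermediate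
7 | epoxy alcohol, 1β-angeloyloxy-3β,4β-epoxy-6β-isopropenyl-3α-methylcyclohexan-2β-ol (1R,2R,3R,4S,6S) | C=C(C)[C@@H]1C[C@@H]2O[C@]2(C)[C@H](O)[C@@H]1OC(=O)/C(C)=C\C | intermediate
8 | bis-angelate, 1β,2β-bis(angeloyloxy)-3β,4β-epoxy-6β-isopropenyl-3α-methylcyclohexane (1R,2R,3S,4S,6S) | C=C(C)[C@@H]1C[C@@H]2O[C@]2(C)[C@H](OC(=O)/C(C)=C\C)[C@@H]1OC(=O)/C(C)=C\C | intermediate
9 | allylic alcohol, 6β-(3-hydroxyprop-1-en-2-yl) analogue of 8 | C=C(CO)[C@@H]1C[C@@H]2O[C@]2(C)[C@H](OC(=O)/C(C)=C\C)[C@@H]1OC(=O)/C(C)=C\C | intermediate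
10 | enal, 6β-(3-oxoprop-1-en-2-yl) analogue of 8 | C=C(C=O)[C@@H]1C[C@@H]2O[C@]2(C)[C@H](OC(=O)/C(C)=C\C)[C@@H]1OC(=O)/C(C)=C\C | intermediate
11 | (−)-B-allyldiisopinocampheylborane (from (+)-α-pinene) | C=CCB([C@@H]1C[C@@H]2C[C@H]([C@H]1C)C2(C)C)[C@@H]1C[C@@H]2C[C@H]([C@H]1C)C2(C)C | starting material
12 | borinate ester, C8–O–B(Ipc)2 derivative of 13 | C=C([C@H](CC=C)OB([C@@H]1C[C@@H]2C[C@H]([C@H]1C)C2(C)C)[C@@H]1C[C@@H]2C[C@H]([C@H]1C)C2(C)C)[C@@H]1C[C@@H]2O[C@]2(C)[C@H](OC(=O)/C(C)=C\C)[C@@H]1OC(=O)/C(C)=C\C | intermediate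
13 | homoallylic alcohol, 6β-[(3S)-3-hydroxyhexa-1,5-dien-2-yl] analogue of 8 (8S) | C=C([C@H](CC=C)O)[C@@H]1C[C@@H]2O[C@]2(C)[C@H](OC(=O)/C(C)=C\C)[C@@H]1OC(=O)/C(C)=C\C | intermediate
14 | acetic anhydride | CC(=O)OC(C)=O | starting material
15 | acetate, 6β-[(3S)-3-acetoxyhexa-1,5-dien-2-yl] analogue of 8 | C=C([C@H](CC=C)OC(C)=O)[C@@H]1C[C@@H]2O[C@]2(C)[C@H](OC(=O)/C(C)=C\C)[C@@H]1OC(=O)/C(C)=C\C | intermediate
16 | 2-methyl-2-butene | CC=C(C)C | starting material
17 | target, (1R,2R,3S,4S,6S,8S)-8-acetoxy-1,2-bis(angeloyloxy)-3,4-epoxybisabola-7(14),10-diene | C=C([C@H](CC=C(C)C)OC(C)=O)[C@@H]1C[C@@H]2O[C@]2(C)[C@H](OC(=O)/C(C)=C\C)[C@@H]1OC(=O)/C(C)=C\C | target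

## Step count and risks

Total steps: 8. Longest linear sequence: 8 steps, from (R)-carvone 1.

Steps most likely to fail:

**Step 1 (proposed new method).** The risks are incomplete inversion at C1 (trans ester), carboxylate attack at C4 of the siloxyallyl cation, loss of HI towards a phenol, and iodine-promoted angelate isomerisation. The isopropenyl group should not compete for the limiting iodine at −78 °C. The fallback uses known chemistry, sets out from 1 and comes back at 5. Kinetic enolisation and silylation as before give 3, and N-bromosuccinimide (THF, −78 °C) gives the 1α-bromo ketone (5S,6S)-6-bromocarvone F1. F1 is isolated and displaced with inversion by CsO2CC(Me)=CHMe (from 2 and Cs2CO3, DMF, 0 °C).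

**Step 4.** The C2 alcohol sits between the epoxide carbon and the C1 ester, so the acylation may stall, and forcing it with nucleophilic catalysts would give tiglate. The fallback sets out from 7 and comes back at 8. Steglich esterification (DCC, DMAP, CH2Cl2) with 2-[bis(2,2,2-trifluoroethoxy)phosphoryl]propanoic acid can be pushed with DMAP because there is no Z-alkene to lose, and gives the C2 phosphonopropanoate F2. Still–Gennari olefination (KN(SiMe3)2, 18-crown-6, THF, −78 °C, then acetaldehyde) then builds the Z-2-methylbut-2-enoate in place.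

**Step 5.** Selenium dioxide may attack the ring C6–H instead of the methyl, and the epoxide may suffer from the acidic selenium species. The fallback sets out from 8 and comes back at 10. Ene-type allylic chlorination with Ca(OCl)2 and solid CO2 (CH2Cl2/H2O, 0 °C) gives the allylic chloride F3. Oxidation with 4-methylmorpholine N-oxide and catalytic NaI (MeCN, 40 °C) converts F3 into enal 10.

## Further compounds

F1 | step 1 | 1α-bromo ketone, (5S,6S)-6-bromo-2-methyl-5-(prop-1-en-2-yl)cyclohex-2-en-1-one | C=C(C)[C@@H]1CC=C(C)C(=O)[C@H]1Br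
F2 | step 4 | C2 2-[bis(2,2,2-trifluoroethoxy)phosphoryl]propanoate of 7 (both epimers at the phosphonate carbon) | C=C(C)[C@@H]1C[C@@H]2O[C@]2(C)[C@H](OC(=O)C(C)P(=O)(OCC(F)(F)F)OCC(F)(F)F)[C@@H]1OC(=O)/C(C)=C\C
F3 | step 5 | allylic chloride, 6β-(3-chloroprop-1-en-2-yl) analogue of 8 | C=C(CCl)[C@@H]1C[C@@H]2O[C@]2(C)[C@H](OC(=O)/C(C)=C\C)[C@@H]1OC(=O)/C(C)=C\C
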